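Remark on the chemistry: the target has no stereocentre and no stereogenic double bond. It is achiral, so the request for a single enantiomer is met trivially and no step needs stereocontrol.

## Structural features

Compound 7 is an achiral wax ester. It has an unbranched, fully saturated C22 acyl chain (C1 = ester carbonyl, C2–C21 = twenty CH2 groups, C22 = CH3), bound through the ester oxygen to an OCH2CH2 spacer that carries the only ring, a monosubstituted benzene. There is no stereocentre, no C=C bond outside the arene and no ring to close, so neither relative nor absolute configuration has to be controlled. The fragile sites are few: the ester (hydrolysis, transesterification, attack by hard organometallics) and the benzylic CH2 with its arene (oxidation). The C1–O bond is the only bond with a polar handle on both sides, which is why it is the cut seen first. The real substance of the molecule lies in the twenty-one C(sp3)–C(sp3) bonds of the chain, most of them so far from C1 that no donor/acceptor logic reaches them. The key step exploits exactly this feature. C11 and C12, the two central methylene carbons, are of like polarity, have no neighbouring group, and lie ten and eleven atoms from C1 and farther still from the benzene ring, so their bond can be made by combining two primary alkyl radicals without leaving a functional scar. Each of these radicals, lengthened by one carboxyl carbon, is a C12 acid of commerce, and a carboxylate is a traceless radical precursor at an anode.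

## Logic of the disconnections

**Disconnection 1 (7 ⇒ 5 + 6 ⇒ 4 + 3).**
- Bond cut: the C11–C12 bond of 7, the central bond of the acyl chain, is cut homolytically into the primary radicals 5 and 6. Each radical centre is then capped with a carboxyl group, which leads back to 4 and 3.
- Reasons for cutting here: it is the point of greatest convergence, since the C22 chain falls into two C11 halves. Both halves, once capped, hold exactly twelve carbons and map onto bulk chemicals. The radical centre of 6 is as far as possible from the ester and the phenyl ring, so 5 and 6 are electronically alike.
- Gain: a chain that otherwise has to be bought whole is built from two short blocks, and nothing has to be removed after the coupling.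
- Demand on the forward step: it must join two carbons of like polarity, favour cross-coupling over homocoupling, stop at the radical stage, and spare the arene, the benzylic CH2 and the ester of 3.
- In one sentence: 7 arises by anodic decarboxylative cross-coupling (mixed Kolbe electrolysis) of 3 with 4, which forms C11–C12 in the middle of the chain. That sentence does not fit the esterification route.

**Disconnection 2 (3 ⇒ 1 + 2).**
- Bond cut: the acyl C12–O bond of 3.
- Reasons for cutting here: it reveals the symmetrical 1 and the simple alcohol 2. The ester is placed before the key step so that the coupling delivers 7 directly, with no later functional group change. The ester also masks the one carboxyl group of 1 that must not be electrolysed.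
- Gain: all remaining complexity disappears and the starting materials are reached.
- Demand on the forward step: only one of two equivalent carboxyl groups may react, so it needs a statistical bias (excess of 1) and a separation based on the number of acid groups.

## Other disconnections considered

Alternative 1: The cut is the acyl C1–O bond of 7, the first that comes to mind. The forward step is esterification of docosanoic acid A1 with 2, either directly (Fischer or Steglich) or through docosanoyl chloride A2. This is one reliable step and remains the benchmark in step count. It forms only the one bond that already has a polar handle and leaves the whole C22 chain to the supplier of A1. It is set aside because it is the conventional disconnection and does not address the chain at all, whereas the chosen plan spends one extra step to build the chain from two C12 bulk acids.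

Alternative 2: The cut is C3–C4. The forward key step is a decarboxylative Giese reaction. Icosanoic acid A3 gives the nonadecyl radical A4, which adds to 2-phenylethyl acrylate A5. The adduct radical, 1-oxo-1-(2-phenylethoxy)docosan-2-yl A6, is then reduced or takes up a hydrogen atom to give 7.
- The polarity match (nucleophilic radical, electron-poor alkene) is good, but the gain in simplicity is marginal. A3 is a saturated C20 fatty acid of the same kind as A1, and only two chain carbons are added.
- A6 can add to a second molecule of A5 (telomerisation) unless it is quenched quickly.
- Unactivated primary carboxylates are the hardest class to oxidise photochemically, so pre-activation would probably be needed, and that removes the advantage in step count.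

Alternative 3: The cut is the alkyl O–CH2 bond. The forward key step is an anti-Markovnikov hydroacyloxylation of styrene A7 with A1 under acridinium photoredox catalysis with a hydrogen-atom donor. The alkene radical cation is attacked by the carboxylate at its terminal carbon to give the 2-(docosanoyloxy)-1-phenylethyl radical A8, which takes up hydrogen.
- The polarity reversal is attractive and the plan is one step long, but the chain is again bought whole in A1.
- The radical cation of unsubstituted A7 should add readily to neutral A7 (dimerisation, polymerisation), while a carboxylate is only a modest nucleophile.
- The oxidation potential of A7 lies at the limit of the excited catalyst.
- The plan therefore takes more risk than the chosen route without simplifying the part of the molecule that holds its bulk.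

Key step: step 2

## Route

Step 1
Reactants: 1 dodecanedioic acid; 2 2-phenylethanol
Product: 3 12-oxo-12-(2-phenylethoxy)dodecanoic acid
Conditions: 1 (3 equiv), 2 (1 equiv), p-TsOH·H2O (5 mol %), toluene, Dean–Stark, reflux; cool, filter off excess 1; SiO2
Reagents that add atoms: none
Why: Fischer esterification with azeotropic removal of water. The two carboxyl groups of 1 are ten CH2 groups apart and react independently, so the outcome is statistical and the threefold excess of 1 should make a second esterification rare. The species present differ in their number of acid groups (two, one, none), so excess 1 should crystallise from cold toluene and 3 should be parted from neutral material on silica or by mild base extraction; no stereocentre is formed.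

Step 2
Reactants: 3 12-oxo-12-(2-phenylethoxy)dodecanoic acid; 4 dodecanoic acid (lauric acid)
Product: 7 2-phenylethyl docosanoate, via undecyl radical 5 (not isolated), via 11-oxo-11-(2-phenylethoxy)undecyl radical 6 (not isolated)
Conditions: 3 (1 equiv), 4 (4 equiv), NaOMe (5 mol % of total acid), MeOH, Pt(+)/Pt(−), undivided cell, ca. 0.25 A cm⁻², 45–50 °C, polarity reversed periodically, stopped while the electrolyte is still acidic; SiO2
Reagents that add atoms: none
Why: Mixed (crossed) Kolbe electrolysis, the anodic decarboxylative radical–radical coupling long used to lengthen fatty acids with half-esters of diacids, is the reaction type relied on. The carboxylates of 3 and 4 are adsorbed on the platinum anode, each gives up one electron, and the acyloxy radicals lose CO2 at once to leave the primary radicals 6 and 5 in a thin layer of high radical concentration, while at the cathode acid protons are reduced to H2, which regenerates carboxylate so that a few mol % of base lasts throughout. Combination of 5 with 6 forms the C11–C12 bond of 7, a union of two carbons of like polarity; no ring is closed and no stereocentre is created, so no mode of closure and no stereocontrol element has to be named. The first selectivity needed is cross-coupling over homocoupling: since the ester of 6 lies ten carbons from the radical centre, 5 and 6 are electronically alike and should combine statistically, so that a fourfold excess of the cheap 4 should steer about four fifths of 6 into 7 on statistical grounds, and the two symmetrical dimers differ from 7 by one ester group each and should separate cleanly on silica. The second is the one-electron (Kolbe) path over the two-electron (Hofer–Moest) path: unstabilised primary radicals without an α-donor are hard to oxidise to cations, and smooth Pt, high current density, weakly acidic methanol and the absence of foreign anions all favour dimerisation. The third is chemoselectivity at the anode: the benzene ring of 3 is a simple monoalkylarene, made slightly poorer by the β-acyloxy group and held at the far end of the chain outside the carboxylate-covered layer, and alkanoic acids with a remote phenyl group are known Kolbe substrates. The ester should survive because the excess of free acid neutralises base as it forms at the cathode, so that methanolysis can begin only if the electrolysis is run past the point where the acids are used up, hence the early stop.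

## Compound list

1 | dodecanedioic acid | OC(=O)CCCCCCCCCCC(=O)O | starting material
2 | 2-phenylethanol | OCCc1ccccc1 | starting material
3 | 12-oxo-12-(2-phenylethoxy)dodecanoic acid (mono-2-phenylethyl dodecanedioate) | OC(=O)CCCCCCCCCCC(=O)OCCc1ccccc1 | intermediate
4 | dodecanoic acid (lauric acid) | CCCCCCCCCCCC(=O)O | starting material
5 | undecyl radical | CCCCCCCCCC[CH2] | intermediate
6 | 11-oxo-11-(2-phenylethoxy)undecyl radical | [CH2]CCCCCCCCCC(=O)OCCc1ccccc1 | intermediate
7 | 2-phenylethyl docosanoate | CCCCCCCCCCCCCCCCCCCCCC(=O)OCCc1ccccc1 | target

## Step count and risks

Total step count: 2. Longest linear sequence: 2 (1 → 3 → 7). The route has only two steps, so both are assessed and no further steps exist to rank.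

**Step 2 (key step).** Four processes could erode it.
- Radical–radical combination is inherently unselective, so part of 6 is lost to homocoupling and disproportionation. This loss can only be biased by the excess of 4, not prevented.
- The waxy, methanol-insoluble products may foul the anode. The potential would then drift and the two-electron pathway and solvent oxidation would gain ground.
- When carboxylate coverage thins towards the end, anodic oxidation of the phenyl ring or the benzylic position may begin to compete.
- If the electrolyte is allowed to turn basic, methanolysis of the phenylethyl ester sets in.

The fallback replaces free-radical statistics by metal-controlled cross-selectivity. It sets out from 3.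
- 3 is activated with N-hydroxyphthalimide and N,N'-diisopropylcarbodiimide (cat. DMAP, CH2Cl2) to give the redox-active ester 1,3-dioxoisoindolin-2-yl 2-phenylethyl dodecanedioate F1.
- Separately, purchased 1-bromoundecane and magnesium in THF give undecylmagnesium bromide F2, which is transmetalated with ZnCl2 (0.5 equiv) to diundecylzinc F3.
- A nickel-catalysed decarboxylative alkyl–alkyl Negishi-type coupling of F1 with F3 (NiCl2·glyme, 4,4'-di-tert-butyl-2,2'-bipyridine, THF/DMF, rt) comes back to the route at 7.

In this sequence the radical from F1 is captured by an alkylnickel species, so the pairing is fixed by the mechanism. There is no anode to attack the arene and no methanol to attack the ester, and the ester tolerates the soft organozinc.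

**Step 1.** The likely trouble is over-esterification of the second, equivalent carboxyl group. The separation may also be awkward, because salts of the long-chain half-ester behave like soaps and emulsify on base extraction.

The fallback differentiates the two chain ends by oxidation state instead of by statistics. It sets out from 2.
- Purchased 12-hydroxydodecanoic acid is esterified with an excess of 2 (p-TsOH, toluene, Dean–Stark; the excess of 2 shifts the ester equilibria away from self-oligomers) to give 2-phenylethyl 12-hydroxydodecanoate F4.
- The primary alcohol of F4 is oxidised with TEMPO (cat.)/PhI(OAc)2 in MeCN–H2O to the acid, which comes back to the route at 3.
- The ester and the benzylic CH2 should be inert to the oxoammonium oxidant.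

## Further compounds

F1 | step 2 | 1,3-dioxoisoindolin-2-yl 2-phenylethyl dodecanedioate | O=C(CCCCCCCCCCC(=O)OCCc1ccccc1)ON1C(=O)c2ccccc2C1=O
F2 | step 2 | undecylmagnesium bromide | CCCCCCCCCCC[Mg]Br
F3 | step 2 | diundecylzinc | CCCCCCCCCCC[Zn]CCCCCCCCCCC
F4 | step 1 | 2-phenylethyl 12-hydroxydodecanoate | OCCCCCCCCCCCC(=O)OCCc1ccccc1
A1 | alternative 1 | docosanoic acid | CCCCCCCCCCCCCCCCCCCCCC(=O)O
A2 | alternative 1 | docosanoyl chloride | CCCCCCCCCCCCCCCCCCCCCC(=O)Cl
A3 | alternative 2 | icosanoic acid | CCCCCCCCCCCCCCCCCCCC(=O)O
A4 | alternative 2 | nonadecyl radical | CCCCCCCCCCCCCCCCCC[CH2]
A5 | alternative 2 | 2-phenylethyl acrylate | C=CC(=O)OCCc1ccccc1
A6 | alternative 2 | 1-oxo-1-(2-phenylethoxy)docosan-2-yl radical | CCCCCCCCCCCCCCCCCCCC[CH]C(=O)OCCc1ccccc1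
A7 | alternative 3 | styrene | C=Cc1ccccc1
A8 | alternative 3 | 2-(docosanoyloxy)-1-phenylethyl radical | CCCCCCCCCCCCCCCCCCCCCC(=O)OC[CH]c1ccccc1
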